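Atom labels (C1 to O34) follow the order of the heavy atoms in the SMILES of the target. Compound numbers are those of the steps and of the compound list.

## Analysis of the target

Chermebilaene B (40) is built on cyclohexane ring A (C2, C3, C5, C6, C11, C18). Ring A is spiro-linked at C11 to a δ-lactone (C11–C12–C13–C14(=O)–O16–C17) and at C18 to a tetrahydrofuran (C18–C19–C20–C31–O34). C31 is an orthoester carbon inside a dioxabicyclo[3.2.1]octane cage (tetrahydropyran C20–C22–C24–C33–O32–C31, dioxolane C28–O30–C31–O32–C33), and the acyloxy ketal carbon C28 is closed onto C25 as a γ-lactone. There are eleven stereocentres (2S,3S,6R,11S,18S,20R,22S,24R,28S,31S,33S). On ring A the C1 methyl, O4, C7, C17 and O34 all lie on one face; C11 and C18 are adjacent fully substituted carbons, and C20 is a third quaternary carbon whose methyl C21 is cis to methyl C23 on the tetrahydropyran. C28 and C31 have no freedom of their own: once C20, C22, C24 and C33 are set, the cage can close in one way only. The orthoester and acyloxy ketal are sensitive to aqueous acid, the lactones to base and hydride, the tertiary C7 carbinol to dehydration, and several β-hydroxy carbonyl intermediates to retro-aldol cleavage. The hard part is the congested C11–C18 bond and the relay of configuration from ring A through the spiro carbon C18 to C20 and into the cage. The strategy rests on one feature: C17 on C11 is cis to O34 on C18 and also cis to C7 on C6. C17 can therefore be a carbonyl carbon whose enolate at C11 adds to a C18 ketone under chelation, while the same carbonyl is held with O10 in a γ-lactone (C6–C7–O10–C17–C11) that delivers C11 on the correct face.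

## Retrosynthetic reasoning

**Cage (40 to 38).** The C31–O32, C31–O30 and C28–O27 bonds are cut. They are carbon–oxygen bonds at the carboxylic acid and ketone oxidation levels, they form reversibly, and the two stereocentres they create (C28, C31) are dictated by the rest. This exposes keto acid 38: a spiro γ-lactone (C31), a free acid (C25), a secondary alcohol (C33) and a methyl ketone (C28). The forward reaction has to remove the silyl groups and lose one molecule of water.

**C24–C33 (38 to 33 and 34).** This is an aldol bond, with the C28 ketone masked as the isopropenyl group of 34 (intermediates 36 and 37). The cut is made here because C24 is α to C25 and because imide 33 can be enolised under soft conditions that leave both lactones alone; a strong base would deprotonate C13 of the δ-lactone first. The aldol must be anti and must place C33 anti to the bulky C20 group; the neighbouring C22 centre directs this.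

**C20–C22 (33 to 30 and 31).** This is a conjugate addition of a C20 nucleophile to crotonoyl imide 31. The nucleophile is generated from butenolide 30 by conjugate reduction, which fixes the enolate position at C20 without any base. The C21 methyl is already on C20, so the larger electrophile enters from the open face of the spiro-lactone, the side of C2–H. The face of C22 is left to a chiral catalyst.

**Butenolide (30 to 26 and 27).** C19=C20 and C31–O34 are cut. A Z-selective olefination of α-hydroxy aldehyde 26 with phosphonate 27 and lactonisation (29), followed by silylation of the C7 alcohol, gives 30.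

**δ-Lactone and C17 (26 to 22).** The C14–O16 bond comes from oxidative lactonisation of a 1,5-diol (25 from 23). C17 is taken back to a lactone carbonyl, and the C14 oxygen to an ester, both reduced by one hydride reagent (23 from 22). C19 is carried as a silyloxymethyl group and oxidised to the aldehyde afterwards.

**Key disconnection, C11–C18 (22 to 20).** Ring A is opened between its two fully substituted carbons. The forward step is a Reformatsky closure by a divalent samarium reductant: the α-bromo lactone gives an enolate at C11, a position that no base could select next to the C18 ketone. An open-chain ester with a separately protected C7 alcohol would also cyclise, but nothing in it would decide which face of C11 bonds to C18; the competing chair transition states differ only in whether C17 or C12 is axial. Tying C17 to O10 as the γ-lactone removes this ambiguity, because the tether on C6 can reach the enolate from one face only.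

**Ketone and bromide (20 to 15).** The C18 ketone and C19 come from the terminal alkene of 15 by dihydroxylation, silylation of the primary alcohol and oxidation (18, 19). The bromide is put on C11 before that (17), while the lactone α-hydrogen is the only acidic C–H; once the ketone exists, its C2–H would be removed first.

**C2–C3 (15 to 13).** A crotylation is chosen over an aldol addition of an ethyl ketone. C6 is a remote β-stereocentre and cannot bias the faces of the C3 aldehyde, so the C2/C3 pair has to be set by a chiral crotylborane, which gives the anti pair with reagent control.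

**C11–C12 and C3 (13 to 8 and 11).** The C12–C14 chain is attached by lactone enolate alkylation with iodide 11 (12), and the allyl group is cleaved to the C3 aldehyde. The pivalate on O at C14 survives amide bases and falls off in the later hydride step.

**Lactone 8 (to 1, 2 and 4).** C6 is set by auxiliary-controlled alkylation of imide 3 with bromoacetate 4 (5). Transesterification (6), double methyl addition at C7 and lactonisation then give 8.

## Alternatives that were turned down

**Alternative 1:** The disconnection is C31–O34, the closure of the tetrahydrofuran at the orthoester level. In the forward step, tertiary alcohol A2 already holds ring A, both spiro-bound quaternary carbons and the tetrahydropyran as a methyl acetal at C31. An O34-centred radical abstracts the anomeric C31–H through a six-membered transition state, the C31 radical is oxidised to the oxocarbenium ion, and O34 closes to the mixed orthoester A1.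
- For it: the orthoester level is reached late, under neutral conditions, by a geometrically ideal 1,5-hydrogen transfer to a weak anomeric C–H. On this point it is gentler than the acid-mediated dehydration that closes the cage in the chosen route.
- Against it: the step makes only a C–O bond. A2 already contains C11, C18, C20 and all ring A centres, so the C11–C18 problem is merely moved into the preparation of A2. An alkoxy radical on C18, next to the quaternary C11, can also fragment by β-scission of C18–C11. A1 still needs exchange of the methoxy group for O30 and lactonisation at C25.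
- Comparison: the chosen strategy spends its key step on the hardest C–C bond and reaches the orthoester by a condensation at the very end.

**Alternative 2:** The disconnections are C6–C11 and C7–O10. Mn(OAc)3 (trivalent manganese) oxidises β-keto ester A4 to the C11 radical; 6-exo addition to the trisubstituted alkene forms C6–C11; the tertiary C7 radical is oxidised to the cation and captured by the ester carbonyl. The product is the ring A ketone A3 with the cis-fused γ-lactone.
- For it: one step makes ring A, the quaternary C11, C6 and the lactone from a short acyclic precursor, and the cis ring fusion is inherent. For ring A alone it is clearly more step-economic than the twelve linear steps to 20.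
- Against it: C18 emerges as a ketone. The tertiary C18 centre with O34 and C19 then has to be made by intermolecular addition to a ketone flanked by the quaternary C11 within a β-keto lactone, where retro-Claisen cleavage and enolisation toward C2 threaten. C6 is set only relative to C2 and C3, through a radical chair with a 1,3-related silyloxy group. The β-silyloxy ketone must also survive hot acidic oxidising conditions.
- Comparison: the chosen strategy sets C18 in the ring-closing step itself through chelation and sets C6 absolutely with an auxiliary.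

**Alternative 3:** C19–C20, C18–O34 and C31–O30 are cut in one cascade that unites the ring A alkene A6 (exocyclic C18=C19) with the bicyclic α-bromo δ-lactone A7. The C20 radical from A7 adds to C19, the tertiary C18 radical is oxidised, the lactone carbonyl oxygen captures the cation, and the C28 hydroxyl closes the dioxolane. The product A5 is the bis-silyl ether of 40.
- For it: it is the most convergent plan. Three bonds, two rings and three stereocentres (C18, C20, C31) arise in one step, the cage fragment is made separately, and A5 is one deprotection from the target. In convergence and in step count after the union it is stronger than the chosen route.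
- Against it: C18 is formed from a planar radical or cation next to the quaternary C11, with nothing that directs O34 to the face of C17. The C19–C20 bond comes from an intermolecular addition of a tertiary radical to a neopentyl-type alkene, which is slow against reduction of A7. The C18 cation invites 1,2-shift or elimination. A6 still contains C11, whose construction the plan does not address.
- Comparison: the chosen route sets C11 and C18 together in a closed, chelated, two-electron transition state and accepts a linear endgame in exchange.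

Key step: step 14

Assumption: 9, 27, 31 and 34 are taken as catalogue compounds; 31 is otherwise made in one step from oxazolidin-2-one and (E)-but-2-enoyl chloride.

## Route

Step 1
Reactants: 1 (4S)-4-benzyl-1,3-oxazolidin-2-one; 2 pent-4-enoyl chloride
Product: 3 (4S)-4-benzyl-3-(pent-4-enoyl)-1,3-oxazolidin-2-one
Conditions: n-BuLi, THF, −78 °C; then 2, −78 to 0 °C
Reagents that add atoms: none
Why: N-acylation of the lithiated oxazolidinone is the standard entry to auxiliary-controlled (Evans) enolate chemistry; the acyl group supplies C7, C6, C5 and C3.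

Step 2
Reactants: 3 (4S)-4-benzyl-3-(pent-4-enoyl)-1,3-oxazolidin-2-one; 4 tert-butyl bromoacetate
Product: 5 tert-butyl (3R)-3-{[(4S)-4-benzyl-2-oxo-1,3-oxazolidin-3-yl]carbonyl}hex-5-enoate
Conditions: NaN(SiMe3)2, THF, −78 °C; then 4, −78 to −40 °C
Reagents that add atoms: none
Why: Evans alkylation: the chelated Z-sodium enolate is alkylated by the reactive α-bromo ester on the face opposite the benzyl group, which sets C6 (R) and brings in C11 and C17.

Step 3
Reactants: 5 tert-butyl (3R)-3-{[(4S)-4-benzyl-2-oxo-1,3-oxazolidin-3-yl]carbonyl}hex-5-enoate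
Product: 6 4-tert-butyl 1-methyl (2R)-2-(prop-2-en-1-yl)butanedioate
Conditions: MeMgBr, MeOH, CH2Cl2, 0 °C
Reagents that add atoms: methanol (as bromomagnesium methoxide), CO
Why: Transesterification of the imide with bromomagnesium methoxide cleaves the exocyclic acyl bond without epimerising C6 and leaves the tert-butyl ester; the auxiliary 1 is recovered.

Step 4
Reactants: 6 4-tert-butyl 1-methyl (2R)-2-(prop-2-en-1-yl)butanedioate
Product: 8 (4R)-5,5-dimethyl-4-(prop-2-en-1-yl)oxolan-2-one, via hydroxy ester 7 (not isolated)
Conditions: MeMgBr (2.2 equiv), THF, −40 to 0 °C; then TFA, CH2Cl2, rt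
Reagents that add atoms: methylmagnesium bromide, C[Mg]Br
Why: Double Grignard addition should take place at the methyl ester and not at the hindered tert-butyl ester, giving the C7 carbinol; acid then cleaves the tert-butyl ester and closes the γ-lactone (gem-dimethyl effect), which ties O10 to C17.

Step 5
Reactants: 9 3-iodopropan-1-ol; 10 2,2-dimethylpropanoyl chloride
Product: 11 3-iodopropyl 2,2-dimethylpropanoate
Conditions: pyridine, CH2Cl2, 0 °C to rt
Reagents that add atoms: none
Why: Acylation of a primary alcohol; the pivalate has no α-hydrogen, withstands the amide bases used later and is removed by the hydride that reduces C17.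

Step 6
Reactants: 8 (4R)-5,5-dimethyl-4-(prop-2-en-1-yl)oxolan-2-one; 11 3-iodopropyl 2,2-dimethylpropanoate
Product: 12 3-[(3R,4R)-5,5-dimethyl-2-oxo-4-(prop-2-en-1-yl)oxolan-3-yl]propyl 2,2-dimethylpropanoate
Conditions: LiN(i-Pr)2, THF, −78 °C; then 11, DMPU, −78 to −30 °C
Reagents that add atoms: none
Why: Alkylation of a γ-lactone lithium enolate with a primary iodide, trans to the allyl group on C6, attaches C12–C14; the C11 configuration is of no consequence because C11 is made planar again in steps 10 and 14.

Step 7
Reactants: 12 3-[(3R,4R)-5,5-dimethyl-2-oxo-4-(prop-2-en-1-yl)oxolan-3-yl]propyl 2,2-dimethylpropanoate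
Product: 13 3-[(3R,4R)-5,5-dimethyl-2-oxo-4-(2-oxoethyl)oxolan-3-yl]propyl 2,2-dimethylpropanoate
Conditions: O3, CH2Cl2, −78 °C; then PPh3
Reagents that add atoms: ozone, [O-][O+]=O
Why: Ozonolysis of the only alkene with reductive work-up gives the C3 aldehyde; lactone and ester are inert.

Step 8
Reactants: 13 3-[(3R,4R)-5,5-dimethyl-2-oxo-4-(2-oxoethyl)oxolan-3-yl]propyl 2,2-dimethylpropanoate
Product: 14 3-{(3R,4R)-4-[(2S,3R)-2-hydroxy-3-methylpent-4-en-1-yl]-5,5-dimethyl-2-oxooxolan-3-yl}propyl 2,2-dimethylpropanoate
Conditions: (E)-crotyl-B(Ipc)2 [from trans-but-2-ene, n-BuLi, KOt-Bu, (+)-Ipc2BOMe, BF3·OEt2], THF/Et2O, −78 °C; then NaBO3·4H2O, H2O, rt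
Reagents that add atoms: (E)-crotyldiisopinocampheylborane of the (−)-α-pinene series, C/C=C/CB([C@H]1C[C@H]2C[C@@H]([C@@H]1C)C2(C)C)[C@H]1C[C@H]2C[C@@H]([C@@H]1C)C2(C)C
Why: Brown crotylboration through a chair Zimmerman–Traxler transition state: the E-crotyl geometry gives the anti C2/C3 pair (C1 methyl and O4 cis on the later ring A), and the reagent made from (+)-Ipc2BOMe adds to the Re face of the aldehyde. C3 (S) and C2 are thus set by the reagent and not by the remote C6 centre.

Step 9
Reactants: 14 3-{(3R,4R)-4-[(2S,3R)-2-hydroxy-3-methylpent-4-en-1-yl]-5,5-dimethyl-2-oxooxolan-3-yl}propyl 2,2-dimethylpropanoate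
Product: 15 3-{(3R,4R)-4-[(2S,3R)-2-{[tert-butyl(dimethyl)silyl]oxy}-3-methylpent-4-en-1-yl]-5,5-dimethyl-2-oxooxolan-3-yl}propyl 2,2-dimethylpropanoate
Conditions: TBSOTf, 2,6-lutidine, CH2Cl2, −78 to 0 °C
Reagents that add atoms: tert-butyldimethylsilyl trifluoromethanesulfonate, CC(C)(C)[Si](C)(C)OS(=O)(=O)C(F)(F)F
Why: Silylation of the hindered secondary alcohol with the silyl triflate; the ether removes the only proton source near the later samarium enolate and stays equatorial on ring A.

Step 10
Reactants: 15 3-{(3R,4R)-4-[(2S,3R)-2-{[tert-butyl(dimethyl)silyl]oxy}-3-methylpent-4-en-1-yl]-5,5-dimethyl-2-oxooxolan-3-yl}propyl 2,2-dimethylpropanoate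
Product: 17 3-{(3R,4S)-3-bromo-4-[(2S,3R)-2-{[tert-butyl(dimethyl)silyl]oxy}-3-methylpent-4-en-1-yl]-5,5-dimethyl-2-oxooxolan-3-yl}propyl 2,2-dimethylpropanoate, via silyl ketene acetal 16 (not isolated)
Conditions: LiN(i-Pr)2, THF, −78 °C; TMSCl; then NBS, −78 °C
Reagents that add atoms: N-bromosuccinimide, O=C1CCC(=O)N1Br
Why: The lactone α-hydrogen is the only acidic C–H at this stage, so the bromide is installed before any ketone exists; bromination of the silyl ketene acetal by NBS at C11 should occur mainly anti to the C6 side chain. Either C11 epimer serves in step 14.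

Step 11
Reactants: 17 3-{(3R,4S)-3-bromo-4-[(2S,3R)-2-{[tert-butyl(dimethyl)silyl]oxy}-3-methylpent-4-en-1-yl]-5,5-dimethyl-2-oxooxolan-3-yl}propyl 2,2-dimethylpropanoate
Product: 18 3-{(3R,4S)-3-bromo-4-[(2S,3R,4RS)-2-{[tert-butyl(dimethyl)silyl]oxy}-4,5-dihydroxy-3-methylpentyl]-5,5-dimethyl-2-oxooxolan-3-yl}propyl 2,2-dimethylpropanoate
Conditions: K2OsO4·2H2O (cat.), NMO, acetone/H2O, rt
Reagents that add atoms: N-methylmorpholine N-oxide, C[N+]1([O-])CCOCC1; water, O
Why: Upjohn dihydroxylation of the terminal alkene; the new C18 carbinol is oxidised in step 13, so its configuration does not matter.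

Step 12
Reactants: 18 3-{(3R,4S)-3-bromo-4-[(2S,3R,4RS)-2-{[tert-butyl(dimethyl)silyl]oxy}-4,5-dihydroxy-3-methylpentyl]-5,5-dimethyl-2-oxooxolan-3-yl}propyl 2,2-dimethylpropanoate
Product: 19 3-{(3R,4S)-3-bromo-4-[(2S,3R,4RS)-2-{[tert-butyl(dimethyl)silyl]oxy}-4-hydroxy-3-methyl-5-[(triethylsilyl)oxy]pentyl]-5,5-dimethyl-2-oxooxolan-3-yl}propyl 2,2-dimethylpropanoate
Conditions: TESCl, imidazole, CH2Cl2, −20 °C
Reagents that add atoms: chlorotriethylsilane, CC[Si](Cl)(CC)CC
Why: Selective silylation of the primary hydroxyl of a 1,2-diol next to a hindered secondary one; C19 is thereby carried at the alcohol level.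

Step 13
Reactants: 19 3-{(3R,4S)-3-bromo-4-[(2S,3R,4RS)-2-{[tert-butyl(dimethyl)silyl]oxy}-4-hydroxy-3-methyl-5-[(triethylsilyl)oxy]pentyl]-5,5-dimethyl-2-oxooxolan-3-yl}propyl 2,2-dimethylpropanoate
Product: 20 3-{(3R,4S)-3-bromo-4-[(2S,3S)-2-{[tert-butyl(dimethyl)silyl]oxy}-3-methyl-4-oxo-5-[(triethylsilyl)oxy]pentyl]-5,5-dimethyl-2-oxooxolan-3-yl}propyl 2,2-dimethylpropanoate
Conditions: Dess–Martin periodinane, NaHCO3, CH2Cl2, rt
Reagents that add atoms: none
Why: Dess–Martin oxidation under buffered, non-basic conditions gives the α-silyloxy ketone without epimerising C2 or eliminating the β-silyloxy group.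

Step 14
Reactants: 20 3-{(3R,4S)-3-bromo-4-[(2S,3S)-2-{[tert-butyl(dimethyl)silyl]oxy}-3-methyl-4-oxo-5-[(triethylsilyl)oxy]pentyl]-5,5-dimethyl-2-oxooxolan-3-yl}propyl 2,2-dimethylpropanoate
Product: 22 cis-fused ring A hydroxy γ-lactone (2S,3S,6R,11R,18S), via samarium enolate 21 (not isolated)
Conditions: SmI2 (2.2 equiv), THF, −78 °C, slow addition of 20; then sat. aq. NH4Cl at −78 °C
Reagents that add atoms: none
Why: Two equivalents of SmI2 reduce the tertiary C–Br bond of the α-bromo lactone much faster than the α-silyloxy ketone, and the C11 radical is reduced again to the samarium enolate 21 (trivalent samarium), so the enolate forms only at C11 although C2–H is more acidic; the closest known reaction type is the SmI2-promoted intramolecular Reformatsky cyclisation of α-bromo esters onto ketones. C11 attacks C18 in a 6-(enolexo)-exo-trig closure that completes ring A. C11 is controlled by the lactone: the tether C5–C3–C2 leaves C6 on one face of the five-membered enolate ring and can reach C11 only from that face, which gives the cis-fused bicycle and places C17 cis to C7. C18 is controlled by chelation: trivalent samarium bridges the enolate oxygen on C17 and the ketone oxygen, and in the only chair that keeps the C3 silyl ether and C7 equatorial this closed arrangement puts O34 equatorial and gauche to C17 (cis) with C19 axial, whereas the C18 epimer would need O34 anti to C17 and an open transition state. The step needs chemoselectivity (C–Br before C=O and before the α C–O bond), which the rate of halide reduction and the absence of a proton source or HMPA should secure. It must also outrun proton transfer from C2–H and retro-aldol cleavage, for which the low temperature and the cold quench are chosen. Both C11 epimers of 20 converge on the same planar enolate.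

Step 15
Reactants: 22 cis-fused ring A hydroxy γ-lactone (2S,3S,6R,11R,18S)
Product: 23 ring A tetraol (2S,3S,6R,11S,18S)
Conditions: LiAlH4, THF, −20 to 20 °C; aq. potassium sodium tartrate work-up
Reagents that add atoms: none
Why: Hydride reduction turns the lactone carbonyl C17 into the primary alcohol, frees the tertiary C7 alcohol and cleaves the pivalate in the same operation; silyl ethers survive, and fast reduction at low temperature should outrun retro-aldol cleavage of the C18 alkoxide.

Step 16
Reactants: 23 ring A tetraol (2S,3S,6R,11S,18S)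
Product: 25 spiro δ-lactone diol (2S,3S,6R,11S,18S), via lactol 24 (not isolated)
Conditions: TEMPO (cat.), PhI(OAc)2, CH2Cl2, rt
Reagents that add atoms: none
Why: TEMPO/PhI(OAc)2 oxidative lactonisation of a 1,5-diol: the unhindered C14 alcohol is oxidised first, the aldehyde is trapped by the C17 hydroxyl as a six-membered lactol and this is oxidised to the δ-lactone; the neopentyl C17 alcohol and the tertiary alcohols should not be oxidised.

Step 17
Reactants: 25 spiro δ-lactone diol (2S,3S,6R,11S,18S)
Product: 26 α-hydroxy aldehyde at C19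
Conditions: (COCl)2, DMSO, CH2Cl2, −78 to −40 °C; then Et3N
Reagents that add atoms: none
Why: Under Swern conditions a primary triethylsilyl ether is cleaved and oxidised directly to the aldehyde, while the secondary silyl ether and the tertiary alcohols are left untouched.

Step 18
Reactants: 26 α-hydroxy aldehyde at C19; 27 ethyl 2-[bis(2,2,2-trifluoroethoxy)phosphoryl]propanoate
Product: 29 spiro-butenolide with free C7 hydroxyl, via (Z)-enoate 28 (not isolated)
Conditions: 27, KN(SiMe3)2, 18-crown-6, THF, −78 °C; then 26, −78 °C to rt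
Reagents that add atoms: none
Why: The Still–Gennari variant of the Horner–Wadsworth–Emmons reaction gives the Z-trisubstituted enoate, whose ester lies cis to the C18 hydroxyl and closes to the butenolide; this forms C19=C20 and C31–O34 and brings in the C21 methyl. The preformed phosphonate anion is not basic enough to deprotonate the tertiary alcohols.

Step 19
Reactants: 29 spiro-butenolide with free C7 hydroxyl
Product: 30 spiro-butenolide C7 triethylsilyl ether
Conditions: TESOTf, 2,6-lutidine, CH2Cl2, 0 °C
Reagents that add atoms: triethylsilyl trifluoromethanesulfonate, CC[Si](CC)(CC)OS(=O)(=O)C(F)(F)F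
Why: The C7 carbinol is the only free hydroxyl once O34 is in the lactone; silylation keeps it from the silane and Lewis acids of the next steps and from dehydration.

Step 20
Reactants: 30 spiro-butenolide C7 triethylsilyl ether; 31 3-[(2E)-but-2-enoyl]-1,3-oxazolidin-2-one
Product: 33 Michael adduct imide (20R,22S), via silyl ketene acetal 32 (not isolated)
Conditions: Et3SiH, RhCl(PPh3)3 (2 mol%), PhMe, 60 °C; then 31, [Cu((S,S)-t-Bu-box)](SbF6)2 (10 mol%), (CF3)2CHOH, CH2Cl2, −78 to −20 °C
Reagents that add atoms: none
Why: Rhodium-catalysed 1,4-hydrosilylation turns the butenolide into the silyl ketene acetal and so places the nucleophilic carbon at C20 only, which no base could do next to the δ-lactone; the copper–bis(oxazoline)-catalysed Mukaiyama–Michael addition to the chelated imide then forms C20–C22. C20 is set by the substrate (attack on the face of the five-membered ring flanked by C2–H and not by C12 of the spiro δ-lactone), and C22 by the catalyst, which must expose the Si face of the β-carbon of 31.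

Step 21
Reactants: 33 Michael adduct imide (20R,22S); 34 2-methylprop-2-enal
Product: 36 anti-aldol imide (24R,33S), via trimethylsilyl ether 35 (not isolated)
Conditions: MgCl2 (20 mol%), Et3N, TMSCl, EtOAc, rt; then TFA (cat.), MeOH, 0 °C
Reagents that add atoms: none
Why: Magnesium halide-catalysed anti-aldol reaction of an N-acyloxazolidinone: soft enolisation touches only the imide, and the Z-enolate reacts through a boat transition state to the anti adduct, which is trapped by silylation. The face of C24 is set by the neighbouring C22 centre: allylic strain puts C22–H in the enolate plane and the aldehyde enters anti to the bulky C20 group, giving C24 (R) and, through the anti mode, C33 (S).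

Step 22
Reactants: 36 anti-aldol imide (24R,33S)
Product: 37 β-hydroxy acid with isopropenyl group
Conditions: LiOH, H2O2, THF/H2O, 0 °C; then Na2SO3; then 1 M HCl to pH 3
Reagents that add atoms: hydrogen peroxide (as lithium hydroperoxide), OO
Why: Hydroperoxide cleaves the exocyclic imide carbonyl selectively and without retro-aldol cleavage; the δ-lactone, should it open, recloses on acidification. This is done before the methyl ketone is unmasked, so no α-hydroxy ketone meets basic peroxide.

Step 23
Reactants: 37 β-hydroxy acid with isopropenyl group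
Product: 38 bis-silylated keto acid
Conditions: O3, CH2Cl2, −78 °C; then Me2S
Reagents that add atoms: ozone, [O-][O+]=O
Why: Ozonolysis of the 1,1-disubstituted alkene unmasks the C28 methyl ketone; no other alkene is present.

Step 24
Reactants: 38 bis-silylated keto acid
Product: 40 chermebilaene B, via desilylated keto acid 39 (not isolated)
Conditions: aq. HF, MeCN, 0 °C to rt; then PPTS, PhMe, 4 Å MS, 60 °C
Reagents that add atoms: none
Why: Fluoride removes both silyl groups; the γ-keto acid closes to its cyclic pseudo-acid (C28–O27), and the resulting cis C28/C33 diol condenses with the spiro-lactone carbonyl C31 under mild acid with removal of water. This is the acid-catalysed formation of a caged orthoester from an ester and a cis-diol; C28 and C31 can take only the target configurations once C20, C22, C24 and C33 are fixed.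

## Compound list

1 | (4S)-4-benzyl-1,3-oxazolidin-2-one | O=C1N[C@@H](Cc2ccccc2)CO1 | starting material
2 | pent-4-enoyl chloride | C=CCCC(=O)Cl | starting material
3 | (4S)-4-benzyl-3-(pent-4-enoyl)-1,3-oxazolidin-2-one | C=CCCC(=O)N1[C@@H](Cc2ccccc2)COC1=O | intermediate
4 | tert-butyl bromoacetate | BrCC(=O)OC(C)(C)C | starting material
5 | tert-butyl (3R)-3-{[(4S)-4-benzyl-2-oxo-1,3-oxazolidin-3-yl]carbonyl}hex-5-enoate | C=CC[C@H](CC(=O)OC(C)(C)C)C(=O)N1[C@@H](Cc2ccccc2)COC1=O | intermediate
6 | 4-tert-butyl 1-methyl (2R)-2-(prop-2-en-1-yl)butanedioate | C=CC[C@H](CC(=O)OC(C)(C)C)C(=O)OC | intermediate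
7 | tert-butyl (3R)-3-(2-hydroxypropan-2-yl)hex-5-enoate (not isolated) | C=CC[C@H](CC(=O)OC(C)(C)C)C(C)(C)O | intermediate
8 | (4R)-5,5-dimethyl-4-(prop-2-en-1-yl)oxolan-2-one | C=CC[C@@H]1CC(=O)OC1(C)C | intermediate
9 | 3-iodopropan-1-ol | OCCCI | starting material
10 | 2,2-dimethylpropanoyl chloride | CC(C)(C)C(=O)Cl | starting material
11 | 3-iodopropyl 2,2-dimethylpropanoate | CC(C)(C)C(=O)OCCCI | intermediate
12 | 3-[(3R,4R)-5,5-dimethyl-2-oxo-4-(prop-2-en-1-yl)oxolan-3-yl]propyl 2,2-dimethylpropanoate | C=CC[C@@H]1[C@@H](CCCOC(=O)C(C)(C)C)C(=O)OC1(C)C | intermediate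
13 | 3-[(3R,4R)-5,5-dimethyl-2-oxo-4-(2-oxoethyl)oxolan-3-yl]propyl 2,2-dimethylpropanoate | O=CC[C@@H]1[C@@H](CCCOC(=O)C(C)(C)C)C(=O)OC1(C)C | intermediate
14 | 3-{(3R,4R)-4-[(2S,3R)-2-hydroxy-3-methylpent-4-en-1-yl]-5,5-dimethyl-2-oxooxolan-3-yl}propyl 2,2-dimethylpropanoate | C[C@H](C=C)[C@@H](O)C[C@@H]1[C@@H](CCCOC(=O)C(C)(C)C)C(=O)OC1(C)C | intermediate
15 | 3-{(3R,4R)-4-[(2S,3R)-2-{[tert-butyl(dimethyl)silyl]oxy}-3-methylpent-4-en-1-yl]-5,5-dimethyl-2-oxooxolan-3-yl}propyl 2,2-dimethylpropanoate | C[C@H](C=C)[C@@H](O[Si](C)(C)C(C)(C)C)C[C@@H]1[C@@H](CCCOC(=O)C(C)(C)C)C(=O)OC1(C)C | intermediate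
16 | trimethylsilyl ketene acetal of 15 (2-silyloxy-4,5-dihydrofuran, C11=C17; not isolated) | C[C@H](C=C)[C@@H](O[Si](C)(C)C(C)(C)C)C[C@@H]1C(CCCOC(=O)C(C)(C)C)=C(O[Si](C)(C)C)OC1(C)C | intermediate
17 | 3-{(3R,4S)-3-bromo-4-[(2S,3R)-2-{[tert-butyl(dimethyl)silyl]oxy}-3-methylpent-4-en-1-yl]-5,5-dimethyl-2-oxooxolan-3-yl}propyl 2,2-dimethylpropanoate | C[C@H](C=C)[C@@H](O[Si](C)(C)C(C)(C)C)C[C@@H]1[C@](Br)(CCCOC(=O)C(C)(C)C)C(=O)OC1(C)C | intermediate
18 | 3-{(3R,4S)-3-bromo-4-[(2S,3R,4RS)-2-{[tert-butyl(dimethyl)silyl]oxy}-4,5-dihydroxy-3-methylpentyl]-5,5-dimethyl-2-oxooxolan-3-yl}propyl 2,2-dimethylpropanoate (both C18 epimers) | C[C@H](C(O)CO)[C@@H](O[Si](C)(C)C(C)(C)C)C[C@@H]1[C@](Br)(CCCOC(=O)C(C)(C)C)C(=O)OC1(C)C | intermediate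
19 | 3-{(3R,4S)-3-bromo-4-[(2S,3R,4RS)-2-{[tert-butyl(dimethyl)silyl]oxy}-4-hydroxy-3-methyl-5-[(triethylsilyl)oxy]pentyl]-5,5-dimethyl-2-oxooxolan-3-yl}propyl 2,2-dimethylpropanoate | C[C@H](C(O)CO[Si](CC)(CC)CC)[C@@H](O[Si](C)(C)C(C)(C)C)C[C@@H]1[C@](Br)(CCCOC(=O)C(C)(C)C)C(=O)OC1(C)C | intermediate
20 | 3-{(3R,4S)-3-bromo-4-[(2S,3S)-2-{[tert-butyl(dimethyl)silyl]oxy}-3-methyl-4-oxo-5-[(triethylsilyl)oxy]pentyl]-5,5-dimethyl-2-oxooxolan-3-yl}propyl 2,2-dimethylpropanoate (Reformatsky precursor) | C[C@H](C(=O)CO[Si](CC)(CC)CC)[C@@H](O[Si](C)(C)C(C)(C)C)C[C@@H]1[C@](Br)(CCCOC(=O)C(C)(C)C)C(=O)OC1(C)C | intermediate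
21 | samarium enolate of 20 at C11 (O-samarium diiodide ketene acetal, trivalent samarium; not isolated) | C[C@H](C(=O)CO[Si](CC)(CC)CC)[C@@H](O[Si](C)(C)C(C)(C)C)C[C@@H]1C(CCCOC(=O)C(C)(C)C)=C(O[Sm](I)I)OC1(C)C | intermediate
22 | cis-fused ring A hydroxy γ-lactone (2S,3S,6R,11R,18S): ring A closed, lactone C6–C7–O10–C17(=O)–C11, C18 hydroxyl and (triethylsilyloxy)methyl, C3 OTBS, C11 3-(pivaloyloxy)propyl | C[C@H]1[C@@H](O[Si](C)(C)C(C)(C)C)C[C@H]2C(C)(C)OC(=O)[C@@]2(CCCOC(=O)C(C)(C)C)[C@]1(O)CO[Si](CC)(CC)CC | intermediate
23 | ring A tetraol (2S,3S,6R,11S,18S): C17 hydroxymethyl and 3-hydroxypropyl on C11, 2-hydroxypropan-2-yl on C6, C18 hydroxyl and (triethylsilyloxy)methyl, C3 OTBS | C[C@H]1[C@@H](O[Si](C)(C)C(C)(C)C)C[C@@H](C(C)(C)O)[C@](CO)(CCCO)[C@]1(O)CO[Si](CC)(CC)CC | intermediate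
24 | spiro lactol at C14 from 23 (ring A centres as in 23; both C14 epimers; not isolated) | C[C@H]1[C@@H](O[Si](C)(C)C(C)(C)C)C[C@@H](C(C)(C)O)[C@]2(CCC(O)OC2)[C@]1(O)CO[Si](CC)(CC)CC | intermediate
25 | spiro δ-lactone diol (2S,3S,6R,11S,18S): C7 and C18 hydroxyls free, C19 OTES, C3 OTBS | C[C@H]1[C@@H](O[Si](C)(C)C(C)(C)C)C[C@@H](C(C)(C)O)[C@]2(CCC(=O)OC2)[C@]1(O)CO[Si](CC)(CC)CC | intermediate
26 | α-hydroxy aldehyde at C19 (ring A centres arranged as in 25) | C[C@H]1[C@@H](O[Si](C)(C)C(C)(C)C)C[C@@H](C(C)(C)O)[C@]2(CCC(=O)OC2)[C@]1(O)C=O | intermediate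
27 | ethyl 2-[bis(2,2,2-trifluoroethoxy)phosphoryl]propanoate | CCOC(=O)C(C)P(=O)(OCC(F)(F)F)OCC(F)(F)F | starting material
28 | (Z)-enoate: ethyl (2Z)-2-methyl-3-(C18)-prop-2-enoate of 26, ester cis to C18 (not isolated) | C[C@H]1[C@@H](O[Si](C)(C)C(C)(C)C)C[C@@H](C(C)(C)O)[C@]2(CCC(=O)OC2)[C@]1(O)/C=C(/C)C(=O)OCC | intermediate
29 | spiro-butenolide (O34–C31(=O)–C20(CH3)=C19–C18) with free C7 hydroxyl, ring A centres arranged as in 40 | C[C@H]1[C@@H](O[Si](C)(C)C(C)(C)C)C[C@@H](C(C)(C)O)[C@]2(CCC(=O)OC2)[C@]12C=C(C)C(=O)O2 | intermediate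
30 | spiro-butenolide C7 triethylsilyl ether | C[C@H]1[C@@H](O[Si](C)(C)C(C)(C)C)C[C@@H](C(C)(C)O[Si](CC)(CC)CC)[C@]2(CCC(=O)OC2)[C@]12C=C(C)C(=O)O2 | intermediate
31 | 3-[(2E)-but-2-enoyl]-1,3-oxazolidin-2-one | C/C=C/C(=O)N1CCOC1=O | starting material
32 | triethylsilyl ketene acetal of the saturated spiro-lactone (C20=C31; not isolated) | C[C@H]1[C@@H](O[Si](C)(C)C(C)(C)C)C[C@@H](C(C)(C)O[Si](CC)(CC)CC)[C@]2(CCC(=O)OC2)[C@]12CC(C)=C(O[Si](CC)(CC)CC)O2 | intermediate
33 | Michael adduct imide (20R,22S): C20 bearing C21 methyl and the C22H(CH3)–C24H2–C25(=O)–oxazolidinone chain | C[C@H]1[C@@H](O[Si](C)(C)C(C)(C)C)C[C@@H](C(C)(C)O[Si](CC)(CC)CC)[C@]2(CCC(=O)OC2)[C@]12C[C@@](C)(C(=O)O2)[C@@H](C)CC(=O)N1CCOC1=O | intermediate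
34 | 2-methylprop-2-enal | CC(=C)C=O | starting material
35 | C33 trimethylsilyl ether of 36 (not isolated) | C[C@H]1[C@@H](O[Si](C)(C)C(C)(C)C)C[C@@H](C(C)(C)O[Si](CC)(CC)CC)[C@]2(CCC(=O)OC2)[C@]12C[C@@](C)(C(=O)O2)[C@@H](C)[C@@H](C(=O)N1CCOC1=O)[C@H](O[Si](C)(C)C)C(C)=C | intermediate
36 | anti-aldol imide (24R,33S): C24 bearing the imide and C33H(OH)–C28(CH3)=CH2 | C[C@H]1[C@@H](O[Si](C)(C)C(C)(C)C)C[C@@H](C(C)(C)O[Si](CC)(CC)CC)[C@]2(CCC(=O)OC2)[C@]12C[C@@](C)(C(=O)O2)[C@@H](C)[C@@H](C(=O)N1CCOC1=O)[C@H](O)C(C)=C | intermediate
37 | β-hydroxy acid (C25 acid, C33 alcohol, isopropenyl at C28) | C[C@H]1[C@@H](O[Si](C)(C)C(C)(C)C)C[C@@H](C(C)(C)O[Si](CC)(CC)CC)[C@]2(CCC(=O)OC2)[C@]12C[C@@](C)(C(=O)O2)[C@@H](C)[C@@H](C(=O)O)[C@H](O)C(C)=C | intermediate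
38 | bis-silylated keto acid (C25 acid, C33 alcohol, C28 methyl ketone; C3 OTBS, C7 OTES) | C[C@H]1[C@@H](O[Si](C)(C)C(C)(C)C)C[C@@H](C(C)(C)O[Si](CC)(CC)CC)[C@]2(CCC(=O)OC2)[C@]12C[C@@](C)(C(=O)O2)[C@@H](C)[C@@H](C(=O)O)[C@H](O)C(C)=O | intermediate
39 | desilylated keto acid (seco form of 40; not isolated) | C[C@H]1[C@@H](O)C[C@@H](C(C)(C)O)[C@]2(CCC(=O)OC2)[C@]12C[C@@](C)(C(=O)O2)[C@@H](C)[C@@H](C(=O)O)[C@H](O)C(C)=O | intermediate
40 | chermebilaene B (2S,3S,6R,11S,18S,20R,22S,24R,28S,31S,33S) | C[C@H]1[C@@H](O)C[C@@H](C(C)(C)O)[C@]2(CCC(=O)OC2)[C@]12C[C@]1(C)[C@@H](C)[C@H]3C(=O)O[C@@]4(C)O[C@@]1(O[C@@H]34)O2 | target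

## Step count and weak points

Total: 24 steps. Longest linear sequence: 23 steps (steps 1–4 and 6–24); step 5 is a one-step side branch.

**Step 14 (key step).** Three processes compete with closure. The samarium enolate can be protonated by C2–H of the ketone, which gives reduced, uncyclised lactone. Electron transfer to the ketone can cleave the α-silyloxy group. Closure through an open transition state would erode the configuration at C18, and the aldolate can revert on warming; joining two fully substituted carbons is slow, which gives all of these room. The fallback keeps the C11–C18 Reformatsky closure but moves the quaternary centre at C18 to a later addition. It sets out from 17: ozonolysis gives aldehyde F1, SmI2 closes ring A onto the far less hindered aldehyde to give the secondary alcohol F2, and Dess–Martin oxidation gives the ring A ketone F3. (Isopropoxydimethylsilyl)methylmagnesium chloride with CeCl3 then adds axially, from the face opposite the lactone and the two axial groups on C2 and C11, to give the silylmethyl carbinol F4. Tamao oxidation (H2O2, KF, KHCO3) gives the diol F5, and TESCl returns to the route at 22.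

**Step 20.** The addition joins a quaternary and a tertiary carbon, so protodesilylation of 32 may outrun C–C bond formation. The facial preference of the catalyst may also be opposed by the intrinsic relative topicity of the two partners, or the ligand enantiomer may prove to deliver the other face of 31 than assumed; either way C22 would be eroded. The fallback replaces catalyst control by auxiliary control. It sets out from 30: hydrosilylation as before, then addition of 32 to (4R)-4-benzyl-3-[(2E)-but-2-enoyl]-1,3-oxazolidin-2-one activated by Et2AlCl, in which the benzyl group shields the face opposite to the one needed, gives the chiral imide F6. LiOH/H2O2 gives the acid F7, and mixed-anhydride acylation of lithiated oxazolidin-2-one (pivaloyl chloride, Et3N, then the lithium salt) returns to the route at 33. The auxiliary is exchanged because its own bias would oppose the substrate bias in step 21.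

**Step 21.** Soft enolisation of the strongly β-branched imide may be slow, and reversible aldolisation before silylation may erode the anti selectivity; 34 may polymerise. The fallback changes the mechanism to an open transition state. From 33, the dibutylboron Z-enolate (Bu2BOTf, i-Pr2NEt) is preformed and treated at −78 °C with 34 precomplexed with Et2AlCl, which gives the anti adduct under the same substrate control and arrives at 36; no new compound is involved.

**Step 24.** The tertiary C7 carbinol may dehydrate under acid, and the condensation may stall at a translactonised hydroxy lactone when the hemi-orthoester collapses instead of losing water. The fallback closes the cage before deprotection. From 38, PPTS and 4 Å MS in toluene act on the silylated keto acid, in which only the C33 hydroxyl and the acid are free, to give the bis-silyl ether of chermebilaene B F8; buffered HF·pyridine in THF/pyridine then arrives at 40.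

**Step 18.** Z selectivity may be poor on the neopentyl-type aldehyde, and the E-enoate cannot lactonise; the α-hydroxy aldehyde may also undergo α-ketol rearrangement under basic conditions. The fallback uses a neutral olefination and corrects the geometry afterwards. From 26, ethyl 2-(triphenylphosphoranylidene)propanoate in toluene gives the (E)-enoate F9; sensitised irradiation (365 nm, thioxanthone) isomerises it to the Z-isomer, which lactonises and arrives at 29.

## Further compounds

F1 | step 14 | 3-{(3R,4S)-3-bromo-4-[(2S,3S)-2-{[tert-butyl(dimethyl)silyl]oxy}-3-methyl-4-oxobutyl]-5,5-dimethyl-2-oxooxolan-3-yl}propyl 2,2-dimethylpropanoate | C[C@H](C=O)[C@@H](O[Si](C)(C)C(C)(C)C)C[C@@H]1[C@](Br)(CCCOC(=O)C(C)(C)C)C(=O)OC1(C)C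
F2 | step 14 | cis-fused ring A γ-lactone with secondary C18 hydroxyl (both C18 epimers) | C[C@H]1[C@@H](O[Si](C)(C)C(C)(C)C)C[C@H]2C(C)(C)OC(=O)[C@@]2(CCCOC(=O)C(C)(C)C)C1O
F3 | step 14 | cis-fused ring A γ-lactone C18 ketone | C[C@H]1[C@@H](O[Si](C)(C)C(C)(C)C)C[C@H]2C(C)(C)OC(=O)[C@@]2(CCCOC(=O)C(C)(C)C)C1=O
F4 | step 14 | C18 tertiary alcohol bearing the (isopropoxydimethylsilyl)methyl group | C[C@H]1[C@@H](O[Si](C)(C)C(C)(C)C)C[C@H]2C(C)(C)OC(=O)[C@@]2(CCCOC(=O)C(C)(C)C)[C@]1(O)C[Si](C)(C)OC(C)C
F5 | step 14 | C18/C19 diol of the cis-fused ring A γ-lactone | C[C@H]1[C@@H](O[Si](C)(C)C(C)(C)C)C[C@H]2C(C)(C)OC(=O)[C@@]2(CCCOC(=O)C(C)(C)C)[C@]1(O)CO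
F6 | step 20 | Michael adduct carrying the (4R)-4-benzyl-oxazolidinone auxiliary | C[C@H]1[C@@H](O[Si](C)(C)C(C)(C)C)C[C@@H](C(C)(C)O[Si](CC)(CC)CC)[C@]2(CCC(=O)OC2)[C@]12C[C@@](C)(C(=O)O2)[C@@H](C)CC(=O)N1[C@H](Cc2ccccc2)COC1=O
F7 | step 20 | Michael adduct C25 carboxylic acid | C[C@H]1[C@@H](O[Si](C)(C)C(C)(C)C)C[C@@H](C(C)(C)O[Si](CC)(CC)CC)[C@]2(CCC(=O)OC2)[C@]12C[C@@](C)(C(=O)O2)[C@@H](C)CC(=O)O
F0 | step 21 | none | none
F8 | step 24 | 3-O-TBS 10-O-TES bis-silyl ether of chermebilaene B | C[C@H]1[C@@H](O[Si](C)(C)C(C)(C)C)C[C@@H](C(C)(C)O[Si](CC)(CC)CC)[C@]2(CCC(=O)OC2)[C@]12C[C@]1(C)[C@@H](C)[C@H]3C(=O)O[C@@]4(C)O[C@@]1(O[C@@H]34)O2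
F9 | step 18 | (E)-enoate isomer of 28 | C[C@H]1[C@@H](O[Si](C)(C)C(C)(C)C)C[C@@H](C(C)(C)O)[C@]2(CCC(=O)OC2)[C@]1(O)/C=C(\C)C(=O)OCC
A1 | alternative 1 | mixed methyl orthoester with tetrahydrofuran and tetrahydropyran closed | C[C@H]1[C@@H](O[Si](C)(C)C(C)(C)C)C[C@@H](C(C)(C)O[Si](CC)(CC)CC)[C@]2(CCC(=O)OC2)[C@]12C[C@]1(C)[C@@H](C)[C@@H](C(=O)OC(C)(C)C)[C@@H](C(C)=O)O[C@]1(OC)O2
A2 | alternative 1 | C18 tertiary alcohol with the tetrahydropyran as C31 methyl acetal (both C31 epimers) | C[C@H]1[C@@H](O[Si](C)(C)C(C)(C)C)C[C@@H](C(C)(C)O[Si](CC)(CC)CC)[C@]2(CCC(=O)OC2)[C@]1(O)C[C@]1(C)[C@@H](C)[C@@H](C(=O)OC(C)(C)C)[C@@H](C(C)=O)OC1OC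
A3 | alternative 2 | ring A ketone with cis-fused γ-lactone | C[C@H]1[C@@H](O[Si](C)(C)C(C)(C)C)C[C@H]2C(C)(C)OC(=O)[C@@]2(CCCOCc2ccccc2)C1=O
A4 | alternative 2 | acyclic β-keto ester with terminal prenyl-type alkene (both C11 epimers) | C[C@H](C(=O)C(CCCOCc1ccccc1)C(=O)OC)[C@@H](O[Si](C)(C)C(C)(C)C)CC=C(C)C
A5 | alternative 3 | bis-silyl ether of chermebilaene B | C[C@H]1[C@@H](O[Si](C)(C)C(C)(C)C)C[C@@H](C(C)(C)O[Si](CC)(CC)CC)[C@]2(CCC(=O)OC2)[C@]12C[C@]1(C)[C@@H](C)[C@H]3C(=O)O[C@@]4(C)O[C@@]1(O[C@@H]34)O2
A6 | alternative 3 | ring A with spiro δ-lactone and exocyclic methylene C18=C19 | C[C@H]1[C@@H](O[Si](C)(C)C(C)(C)C)C[C@@H](C(C)(C)O[Si](CC)(CC)CC)[C@]2(CCC(=O)OC2)C1=C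
A7 | alternative 3 | bicyclic α-bromo δ-lactone with C28 hemiketal (both C20 epimers) | C[C@H]1[C@H]2C(=O)O[C@@](C)(O)[C@H]2OC(=O)C1(C)Br
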